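Ring numbering used below: O1, C2 (CH–CH3), C3 (CH–CH2OH), C4 (CH–CH2CO2R), C5 (C–CO2Me), C6 (=CH–O).
Retrosynthesis: the C3 hydroxymethyl group is taken back to a formyl group, the side-chain ester is cut at its O–alkyl bond into hydroxytyrosol and a dihydropyran acetic acid, and the ring is then cut across O1–C2 and C3–C4 into (E)-but-2-enal and the enol of dimethyl 2-formylglutaconate.
Enabling feature: O1–C6H=C5(CO2Me) is the enol ether of a 2-formyl ester and C4 carries a CH2CO2R arm, so O1 and C4 are the nucleophilic enol oxygen and the acrylate β-carbon of a 2-(hydroxymethylidene)glutaconate; C2–C3 with a formyl group on C3 is an enal, electrophilic at C2 and, after conjugate addition, nucleophilic at C3.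
Forward: formylation of dimethyl glutaconate; amine-catalysed oxa-Michael/Michael annulation with crotonaldehyde closes the only ring; an esterase tells the aliphatic methyl ester from the ring ester; Mitsunobu esterification joins hydroxytyrosol; the aldehyde is reduced last.
Stereochemistry: C4 comes from the chiral secondary amine in the C–C bond-forming step; C3 (enolisable) and C2 (reversible oxa-Michael addition) then settle into the most stable arrangement relative to C4, which is that of the target.

Key step: step 2

Assumption: with C4 fixed as S, the (2S,3S) 3-formyl dihydropyran (the configuration of elenolic acid) is taken to be the most stable of the four C2/C3 diastereomers, so that equilibration converges on it.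

Step 1
Reactants: 1 dimethyl (E)-pent-2-enedioate (dimethyl glutaconate); 2 methyl formate
Product: 3 dimethyl (2Z,3E)-2-(hydroxymethylidene)pent-3-enedioate
Conditions: NaH (1.2 equiv), HCO2Me (5 equiv), THF, 0 °C to rt; then cold 1 M HCl, extraction, used crude
Reagents that add atoms: none
Why: Claisen-type C-formylation of the glutaconate anion, whose two reactive termini are equivalent, driven by formation of the stabilised hydroxymethylene enolate; no stereocentre is formed and the enol geometry stays mobile through the formyl tautomer.

Step 2
Reactants: 3 dimethyl (2Z,3E)-2-(hydroxymethylidene)pent-3-enedioate; 4 (E)-but-2-enal (crotonaldehyde)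
Product: 7 methyl (2S,3S,4S)-3-formyl-4-(2-methoxy-2-oxoethyl)-2-methyl-3,4-dihydro-2H-pyran-5-carboxylate (methyl elenolate), via catalyst-bound enamine 5 (not isolated), via all-trans C2 epimer 6 (not isolated)
Conditions: (S)-2-[diphenyl(trimethylsilyloxy)methyl]pyrrolidine (20 mol%), PhCO2H (20 mol%), toluene, 0 °C to rt; then Et3N (0.5 equiv), rt, until the diastereomer composition is constant
Reagents that add atoms: none
Why: Proposed new method: the iminium ion formed from 4 and the amine should take the enol oxygen of 3 at its β-carbon (reversible oxa-Michael addition, O1–C2), and the enamine 5 should then close the dihydropyran by an irreversible 6-exo-trig Michael addition of its α-carbon to the acrylate β-carbon (C3–C4), after which hydrolysis releases the amine; the closest known reaction type is the diarylprolinol-silyl-ether-catalysed domino oxa-Michael/Michael reaction of 2-hydroxycinnamates or 2-(2-nitrovinyl)phenols with enals to chromans, the new element being a vinylogous-acid enol OH in place of the phenol. C4 is set in the C–C bond formation by the catalyst, whose diphenyl(silyloxy)methyl group blocks one face of the (E)-enamine, together with a chair-like transition state in which enamine and acrylate are synclinal and both pseudo-equatorial (3,4-trans), which should give 4S with the (S)-amine. C3 is set by the same enamine face (3S) and, being enolisable, stays trans to the C4 arm. C2 is set first by the blocked face of the iminium ion (2R, all-trans 6) and is then inverted to 2S by Et3N-mediated retro-oxa-Michael/oxa-Michael equilibration, because only the 2S epimer can keep the C4 arm pseudo-axial (no strain with the C5 ester), the formyl group axial and the methyl group equatorial. The step needs O-alkylation of the ambident dienol to win over C-alkylation, which the substrate should secure itself: its two carbon sites (C5, which would become quaternary, and the acrylate α-carbon) give adducts of a strongly acidic carbon acid that can revert by retro-Michael reaction, whereas only the O-adduct has a six-membered Michael exit.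

Step 3
Reactants: 7 methyl elenolate
Product: 8 2-[(2S,3S,4S)-3-formyl-5-(methoxycarbonyl)-2-methyl-3,4-dihydro-2H-pyran-4-yl]acetic acid (elenolic acid)
Conditions: pig liver esterase, phosphate buffer pH 7.2/acetone 9:1, 25 °C; then pH 3, EtOAc extraction
Reagents that add atoms: water (O)
Why: Enzymatic ester hydrolysis (carboxylesterase): the unhindered aliphatic CH2CO2Me is a normal esterase substrate, whereas the ring ester is a vinylogous carbonate deactivated by O1 and should be left, and the neutral pH avoids base-induced opening of the β-alkoxy aldehyde; no stereocentre is touched.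

Step 4
Reactants: 8 elenolic acid; 9 2-(3,4-dihydroxyphenyl)ethanol (hydroxytyrosol)
Product: 10 methyl (2S,3S,4S)-4-{2-[2-(3,4-dihydroxyphenyl)ethoxy]-2-oxoethyl}-3-formyl-2-methyl-3,4-dihydro-2H-pyran-5-carboxylate (closed monoaldehyde form of oleuropein aglycone)
Conditions: PPh3 (1.2 equiv), DIAD (1.2 equiv), THF, 0 °C to rt, argon
Reagents that add atoms: none
Why: Mitsunobu esterification: the betaine is protonated by the carboxylic acid of 8, which is far more acidic than the catechol OH groups, and the primary alcohol of 9 is activated as its alkoxyphosphonium ion and displaced by the carboxylate, so the aryl-ethyl ester should form without phenol protection; the carbinol carbon is primary and no stereocentre is involved.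

Step 5
Reactants: 10 closed monoaldehyde form of oleuropein aglycone
Product: 11 methyl (2S,3R,4S)-4-{2-[2-(3,4-dihydroxyphenyl)ethoxy]-2-oxoethyl}-3-(hydroxymethyl)-2-methyl-3,4-dihydro-2H-pyran-5-carboxylate (target)
Conditions: NaBH4 (1.0 equiv), CeCl3·7H2O (1.0 equiv), MeOH, −40 °C, 20 min; then AcOH, pH 6 buffer
Reagents that add atoms: none
Why: Chemoselective 1,2-reduction of the only aldehyde under Luche-type conditions: both esters, the vinylogous carbonate C=C and the catechol are inert at −40 °C, and C3 is kept, not created (its descriptor changes from S to R only because CHO becomes CH2OH); the short, cold, buffered protocol limits attack of the new alkoxide on the side-chain ester, which the trans-diaxial placing of the two arms also disfavours.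

Compound list
1 | dimethyl (E)-pent-2-enedioate (dimethyl glutaconate) | COC(=O)C/C=C/C(=O)OC | starting material
2 | methyl formate | COC=O | starting material
3 | dimethyl (2Z,3E)-2-(hydroxymethylidene)pent-3-enedioate | COC(=O)/C=C/C(=C/O)C(=O)OC | intermediate
4 | (E)-but-2-enal (crotonaldehyde) | C/C=C/C=O | starting material
5 | dimethyl (2E,3E)-2-[({(2R,3E)-4-[(2S)-2-{diphenyl[(trimethylsilyl)oxy]methyl}pyrrolidin-1-yl]but-3-en-2-yl}oxy)methylidene]pent-3-enedioate (catalyst-bound enamine of the oxa-Michael adduct) | C[C@@H](O/C=C(\C=C\C(=O)OC)C(=O)OC)/C=C/N1CCC[C@H]1C(O[Si](C)(C)C)(c1ccccc1)c1ccccc1 | intermediate (not isolated)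
6 | methyl (2R,3S,4S)-3-formyl-4-(2-methoxy-2-oxoethyl)-2-methyl-3,4-dihydro-2H-pyran-5-carboxylate (all-trans C2 epimer) | COC(=O)C1=CO[C@H](C)[C@@H](C=O)[C@@H]1CC(=O)OC | intermediate (not isolated)
7 | methyl (2S,3S,4S)-3-formyl-4-(2-methoxy-2-oxoethyl)-2-methyl-3,4-dihydro-2H-pyran-5-carboxylate (methyl elenolate) | COC(=O)C1=CO[C@@H](C)[C@@H](C=O)[C@@H]1CC(=O)OC | intermediate
8 | 2-[(2S,3S,4S)-3-formyl-5-(methoxycarbonyl)-2-methyl-3,4-dihydro-2H-pyran-4-yl]acetic acid (elenolic acid) | COC(=O)C1=CO[C@@H](C)[C@@H](C=O)[C@@H]1CC(=O)O | intermediate
9 | 2-(3,4-dihydroxyphenyl)ethanol (hydroxytyrosol) | OCCc1ccc(O)c(O)c1 | starting material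
10 | methyl (2S,3S,4S)-4-{2-[2-(3,4-dihydroxyphenyl)ethoxy]-2-oxoethyl}-3-formyl-2-methyl-3,4-dihydro-2H-pyran-5-carboxylate | COC(=O)C1=CO[C@@H](C)[C@@H](C=O)[C@@H]1CC(=O)OCCc1ccc(O)c(O)c1 | intermediate
11 | methyl (2S,3R,4S)-4-{2-[2-(3,4-dihydroxyphenyl)ethoxy]-2-oxoethyl}-3-(hydroxymethyl)-2-methyl-3,4-dihydro-2H-pyran-5-carboxylate | COC(=O)C1=CO[C@@H](C)[C@@H](CO)[C@@H]1CC(=O)OCCc1ccc(O)c(O)c1 | target

Total step count: 5. Longest linear sequence: 5 steps (1 → 3 → 7 → 8 → 10 → 11); 2, 4 and 9 enter as commercial materials.

Steps most likely to fail

Step 2 (proposed new method). Three processes may defeat it. The iminium ion may alkylate the dienol at carbon instead of at oxygen (at C5, or at the acrylate α-carbon followed by aldol condensation to a carbocycle). The amine may be arrested by condensation with the hydroxymethylidene group. Facial selectivity at C4 may be low, or the convergence at C2 incomplete. The fallback makes the two bonds one after the other by known reaction types and sets out from 3. Mitsunobu O-alkylation of the enol OH of 3 with (2S)-4,4-dimethoxybutan-2-ol F1 (from commercial 4,4-dimethoxybutan-2-one by baker's yeast or ketoreductase reduction; PPh3, DIAD, THF) should form the O–C2 bond by SN2 displacement with inversion and give the enol ether dimethyl (2E,3E)-2-({[(2R)-4,4-dimethoxybutan-2-yl]oxy}methylidene)pent-3-enedioate F2, whose enol-ether geometry can equilibrate as a push–pull alkene. Mild acetal hydrolysis (PPTS, acetone/water) should give the aldehyde dimethyl (2E,3E)-2-({[(2R)-4-oxobutan-2-yl]oxy}methylidene)pent-3-enedioate F3. The amine-catalysed intramolecular Michael addition of this aldehyde to the tethered acrylate, with the same (S)-amine (matched with the 2R centre, its enamine being 5), should give 6, and the Et3N equilibration of step 2 brings the sequence back to the route at 7.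

Step 5. The new alkoxide (or its borate) may attack the side-chain ester, giving δ-lactonisation with loss of hydroxytyrosol, and the basic medium may open the ring by β-elimination before reduction is complete. The fallback replaces the hydride reagent by a biocatalytic reduction in which no alkoxide is formed: an NADPH-dependent alcohol dehydrogenase (ketoreductase class) with glucose/glucose dehydrogenase cofactor recycling in pH 7 buffer with a little DMSO at 25 °C. It sets out from 10 and returns at 11 and makes no new compound (F0).

Step 4. The unprotected catechol may be O-alkylated or oxidised under the redox-condensation conditions, or the acid may be transferred to the reduced azodicarboxylate. The fallback protects the catechol and uses a carbodiimide coupling; it sets out from 9 and 8 and returns at 11. Benzylation of 9 (BnBr, K2CO3, acetone, reflux; only the phenols react) should give 2-[3,4-bis(benzyloxy)phenyl]ethan-1-ol F4. Coupling with 8 (EDC·HCl, DMAP, CH2Cl2, 0 °C) should give methyl (2S,3S,4S)-4-(2-{2-[3,4-bis(benzyloxy)phenyl]ethoxy}-2-oxoethyl)-3-formyl-2-methyl-3,4-dihydro-2H-pyran-5-carboxylate F5. Reduction as in step 5 should give methyl (2S,3R,4S)-4-(2-{2-[3,4-bis(benzyloxy)phenyl]ethoxy}-2-oxoethyl)-3-(hydroxymethyl)-2-methyl-3,4-dihydro-2H-pyran-5-carboxylate F6. Hydrogenolysis (H2 at 1 atm, Pd/C, EtOAc, rt), under which the push–pull C5=C6 bond should survive, gives 11.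

Further compounds
F1 | step 2 | (2S)-4,4-dimethoxybutan-2-ol | C[C@H](O)CC(OC)OC
F2 | step 2 | dimethyl (2E,3E)-2-({[(2R)-4,4-dimethoxybutan-2-yl]oxy}methylidene)pent-3-enedioate | C[C@H](CC(OC)OC)O/C=C(\C=C\C(=O)OC)C(=O)OC
F3 | step 2 | dimethyl (2E,3E)-2-({[(2R)-4-oxobutan-2-yl]oxy}methylidene)pent-3-enedioate | C[C@H](CC=O)O/C=C(\C=C\C(=O)OC)C(=O)OC
F0 | step 5 | none | none
F4 | step 4 | 2-[3,4-bis(benzyloxy)phenyl]ethan-1-ol | OCCc1ccc(OCc2ccccc2)c(OCc2ccccc2)c1
F5 | step 4 | methyl (2S,3S,4S)-4-(2-{2-[3,4-bis(benzyloxy)phenyl]ethoxy}-2-oxoethyl)-3-formyl-2-methyl-3,4-dihydro-2H-pyran-5-carboxylate | COC(=O)C1=CO[C@@H](C)[C@@H](C=O)[C@@H]1CC(=O)OCCc1ccc(OCc2ccccc2)c(OCc2ccccc2)c1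
F6 | step 4 | methyl (2S,3R,4S)-4-(2-{2-[3,4-bis(benzyloxy)phenyl]ethoxy}-2-oxoethyl)-3-(hydroxymethyl)-2-methyl-3,4-dihydro-2H-pyran-5-carboxylate | COC(=O)C1=CO[C@@H](C)[C@@H](CO)[C@@H]1CC(=O)OCCc1ccc(OCc2ccccc2)c(OCc2ccccc2)c1
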